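**Retrosynthetic overview**

1. Ring A (the butanoylphloroglucinol core) comes from phloroglucinol; the two identical 2-propanoyl-4,4-dimethylcyclohexane-1,3,5-trione (filicinic) rings B and B′ on the CH2 bridges are the only skeletal rings to build, and both are closed last, in one operation.
2. Key disconnection in each of B and B′: the ring bond C1–C2 (C1 = ring C=O flanked by the bridge-bearing C6 and the propanoyl-bearing C2), an intramolecular Claisen bond; this unfolds each ring to the chain ArCH2–CH(C6)(C1OOAr)–CO–CMe2–CO–CH2–CO–Et.
3. Enabling feature: ring B is a cyclic tri-β-carbonyl array (C1=O, C3–OH, C5–OH, plus the propanoyl on C2) with a quaternary, non-enolisable C4 (CMe2). Its C1 sits where the ring A phenol oxygen ortho to the CH2 bridge can hold it as a six-membered aryl lactone (O, C1, C6, CH2 and two carbons of ring A); this temporary dihydrocoumarin ring activates C1 and is opened by the same acyl transfer that closes ring B.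
4. The chain is assembled with its 1,3-diketone masked as a 3-ethylisoxazole: twofold Knoevenagel condensation/lactonisation of 5-butanoyl-2,4,6-trihydroxyisophthalaldehyde with an isoxazolyl β-keto ester, then hydrogenation (C=C and N–O) and hydrolysis.
5. Order of ring formation: ring A (bought) → isoxazole (masking ring) → two temporary pyranone rings → ring B, then ring B′ (last), with the temporary rings consumed.

Key step: step 7

**Remarks on the chemistry**

- The two lactone rings of the bis-lactone intermediates are drawn on the hydroxyls flanking the butanoyl group (linear pyrano[3,2-g]chromene). An angular regioisomer using the central hydroxyl would give the same final product, because every aryl oxygen is set free in the last step.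
- Methyl 2,2-dimethylbut-3-ynoate is taken as a catalogue compound.
- Triketones are drawn in one enol form. The lactone α-carbons of the dihydrocoumarin intermediates are configurationally labile (β-keto lactones), so they carry no descriptors; they become enol carbons in the last step, and the target has no stereocentre.

**Route**

Step 1
Reactants: 1 benzene-1,3,5-triol (phloroglucinol)
Product: 3 2,4,6-trihydroxybenzene-1,3-dicarbaldehyde, via bis-iminium salt 2 (not isolated)
Conditions: POCl3 (2.5 equiv), DMF (2.5 equiv), EtOAc, 0 → 25 °C; then H2O, 25 °C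
Reagents that add atoms: N,N-dimethylformamide, CN(C)C=O; water, O
Why: Vilsmeier–Haack formylation, in which the very electron-rich ring should take up two chloroiminium electrophiles while the two iminium groups then deactivate it against a third, and aqueous hydrolysis should release the dialdehyde.

Step 2
Reactants: 3 2,4,6-trihydroxybenzene-1,3-dicarbaldehyde; 4 butanoyl chloride
Product: 5 5-butanoyl-2,4,6-trihydroxybenzene-1,3-dicarbaldehyde
Conditions: AlCl3 (4 equiv), PhNO2, 60 °C; then ice, 1 M HCl
Reagents that add atoms: none
Why: Friedel–Crafts acylation at the single free ring position, which remains activated by three hydroxyl groups, with any O-acylated material expected to converge by Fries rearrangement under the same Lewis acid.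

Step 3
Reactants: 6 1-nitropropane; 7 methyl 2,2-dimethylbut-3-ynoate
Product: 9 methyl 2-(3-ethyl-1,2-oxazol-5-yl)-2-methylpropanoate, via propanenitrile oxide 8 (not isolated)
Conditions: PhNCO (2.2 equiv), Et3N (cat.), toluene, 25 → 60 °C
Reagents that add atoms: none
Why: Dehydration of the primary nitroalkane with phenyl isocyanate should give the nitrile oxide, whose 1,3-dipolar (Huisgen) cycloaddition to the terminal alkyne places the bulky substituent at C5 and delivers the 3,5-disubstituted isoxazole as a masked 1,3-diketone.

Step 4
Reactants: 9 methyl 2-(3-ethyl-1,2-oxazol-5-yl)-2-methylpropanoate; 10 methyl acetate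
Product: 12 methyl 4-(3-ethyl-1,2-oxazol-5-yl)-4-methyl-3-oxopentanoate, via lithium ester enolate 11 (not isolated)
Conditions: LDA (2.4 equiv), 10 (2.4 equiv), THF, −78 °C; then 9, −78 → −30 °C; then 1 M HCl
Reagents that add atoms: none
Why: Crossed Claisen condensation in which the non-enolisable, isoxazolyl-activated ester can act only as the acceptor and the second equivalent of enolate should hold the product as its enolate until the quench.

Step 5
Reactants: 5 5-butanoyl-2,4,6-trihydroxybenzene-1,3-dicarbaldehyde; 12 methyl 4-(3-ethyl-1,2-oxazol-5-yl)-4-methyl-3-oxopentanoate (2.2 equiv)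
Product: 13 10-butanoyl-3,7-bis[2-(3-ethyl-1,2-oxazol-5-yl)-2-methylpropanoyl]-5-hydroxy-2H,8H-pyrano[3,2-g]chromene-2,8-dione
Conditions: piperidine (20 mol%), AcOH (20 mol%), EtOH, reflux
Reagents that add atoms: none
Why: Twofold Knoevenagel condensation of the ortho-hydroxy aldehydes with the only active methylene of 12, each followed by lactonisation of a neighbouring phenol onto the methyl ester (the standard 3-acylcoumarin synthesis), while the isoxazole keeps the future diketone carbon silent.

Step 6
Reactants: 13 10-butanoyl-3,7-bis[2-(3-ethyl-1,2-oxazol-5-yl)-2-methylpropanoyl]-5-hydroxy-2H,8H-pyrano[3,2-g]chromene-2,8-dione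
Product: 16 10-butanoyl-3,7-bis(2,2-dimethyl-3,5-dioxoheptanoyl)-5-hydroxy-3,4,6,7-tetrahydro-2H,8H-pyrano[3,2-g]chromene-2,8-dione, via hydrogenated bis-isoxazole 14 (not isolated), via bis-enaminone 15 (not isolated)
Conditions: H2 (1 atm), Pd/C (10%), EtOAc–AcOH (9:1), 25 °C; filter; then 1 M HCl–THF, 25 °C
Reagents that add atoms: water, O
Why: Heterogeneous hydrogenation should first saturate the electron-poor C3=C4 bonds of the 3-acylcoumarins and then cleave the weak isoxazole N–O bonds to the Z-β-enaminones, which dilute acid should hydrolyse to the 1,3-diketones, the acidic medium keeping the enaminone carbon from attacking the aryl lactone.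

Step 7
Reactants: 16 10-butanoyl-3,7-bis(2,2-dimethyl-3,5-dioxoheptanoyl)-5-hydroxy-3,4,6,7-tetrahydro-2H,8H-pyrano[3,2-g]chromene-2,8-dione
Product: 18 2,2'-[(5-butanoyl-2,4,6-trihydroxy-1,3-phenylene)bis(methylene)]bis(3,5-dihydroxy-4,4-dimethyl-6-propanoylcyclohexa-2,5-dien-1-one), via monocyclised lactone 17 (not isolated)
Conditions: Et3N (6 equiv), DMAP (20 mol%), MeCN (0.01 M), 0 → 25 °C; then cold 1 M HCl
Reagents that add atoms: none
Why: Et3N should ionise each 1,3-diketone while part of the β-keto lactone stays neutral, the diketonate carbon then adds to the adjacent aryl lactone carbonyl and the tetrahedral intermediate collapses with loss of the acyl-stabilised phenoxide, so that each temporary pyranone ring opens as a carbocycle closes and the whole change is an isomerisation without by-product, DMAP returning any O-acylated (enol lactone) material to the C-acylation manifold. The closest known reaction types are the Claisen (Dieckmann-type) cyclisation of 3,5,7-triketo esters to acylphloroglucinols, the alkoxide-induced isomerisation of 6-alkylidenepyran-2,4-dione enol lactones (ketene lactone trimers) to cyclohexane-1,3,5-triones, and the amine/DMAP- or cyanide-mediated rearrangement of enol esters to 2-acyl-1,3-diones. Each ring closes by 6-exo-trig attack of an enolate carbon on the lactone C=O, first to 17 and then, as the last ring closure of the skeleton, to 18. No stereocentre is formed, and the labile lactone α-centres of 16 become enol carbons. The step needs C- over O-acylation and Claisen over aldol closure: the quaternary CMe2 carbon blocks the aromatising aldol mode, leaves the diketone carbon as the only carbon nucleophile that can reach the lactone carbonyl through a six-membered transition state and favours closure by the gem-dialkyl effect, while the aryl ester activation allows an amine base mild enough to spare the CH2 bridges. The acidic 2-acyl-1,3,5-trione products should leave the equilibria as triethylammonium enolates, which makes the closure one-way.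

**Compound list**

1 | benzene-1,3,5-triol (phloroglucinol) | Oc1cc(O)cc(O)c1 | starting material
2 | N,N'-[(2,4,6-trihydroxy-1,3-phenylene)dimethylidyne]bis(N-methylmethanaminium) dichloride (bis-iminium salt) | C[N+](C)=Cc1c(O)cc(O)c(C=[N+](C)C)c1O.[Cl-].[Cl-] | intermediate
3 | 2,4,6-trihydroxybenzene-1,3-dicarbaldehyde | O=Cc1c(O)cc(O)c(C=O)c1O | intermediate
4 | butanoyl chloride | CCCC(=O)Cl | starting material
5 | 5-butanoyl-2,4,6-trihydroxybenzene-1,3-dicarbaldehyde | CCCC(=O)c1c(O)c(C=O)c(O)c(C=O)c1O | intermediate
6 | 1-nitropropane | CCC[N+](=O)[O-] | starting material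
7 | methyl 2,2-dimethylbut-3-ynoate | COC(=O)C(C)(C)C#C | starting material
8 | propanenitrile oxide | CCC#[N+][O-] | intermediate
9 | methyl 2-(3-ethyl-1,2-oxazol-5-yl)-2-methylpropanoate | COC(=O)C(C)(C)c1cc(CC)no1 | intermediate
10 | methyl acetate | COC(C)=O | starting material
11 | lithium 1-methoxyethen-1-olate (lithium enolate of methyl acetate) | [Li+].[O-]C(=C)OC | intermediate
12 | methyl 4-(3-ethyl-1,2-oxazol-5-yl)-4-methyl-3-oxopentanoate | COC(=O)CC(=O)C(C)(C)c1cc(CC)no1 | intermediate
13 | 10-butanoyl-3,7-bis[2-(3-ethyl-1,2-oxazol-5-yl)-2-methylpropanoyl]-5-hydroxy-2H,8H-pyrano[3,2-g]chromene-2,8-dione | CCCC(=O)c1c2OC(=O)C(C(=O)C(C)(C)c3cc(CC)no3)=Cc2c(O)c2C=C(C(=O)C(C)(C)c3cc(CC)no3)C(=O)Oc12 | intermediate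
14 | 10-butanoyl-3,7-bis[2-(3-ethyl-1,2-oxazol-5-yl)-2-methylpropanoyl]-5-hydroxy-3,4,6,7-tetrahydro-2H,8H-pyrano[3,2-g]chromene-2,8-dione (labile C3/C7 epimers) | CCCC(=O)c1c2OC(=O)C(C(=O)C(C)(C)c3cc(CC)no3)Cc2c(O)c2CC(C(=O)C(C)(C)c3cc(CC)no3)C(=O)Oc12 | intermediate
15 | 3,7-bis[(4Z)-5-amino-2,2-dimethyl-3-oxohept-4-enoyl]-10-butanoyl-5-hydroxy-3,4,6,7-tetrahydro-2H,8H-pyrano[3,2-g]chromene-2,8-dione (labile C3/C7 epimers) | CCCC(=O)c1c2OC(=O)C(C(=O)C(C)(C)C(=O)/C=C(\N)CC)Cc2c(O)c2CC(C(=O)C(C)(C)C(=O)/C=C(\N)CC)C(=O)Oc12 | intermediate
16 | 10-butanoyl-3,7-bis(2,2-dimethyl-3,5-dioxoheptanoyl)-5-hydroxy-3,4,6,7-tetrahydro-2H,8H-pyrano[3,2-g]chromene-2,8-dione (labile C3/C7 epimers) | CCCC(=O)c1c2OC(=O)C(C(=O)C(C)(C)C(=O)CC(=O)CC)Cc2c(O)c2CC(C(=O)C(C)(C)C(=O)CC(=O)CC)C(=O)Oc12 | intermediate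
17 | 8-butanoyl-6-[(2,4-dihydroxy-3,3-dimethyl-6-oxo-5-propanoylcyclohexa-1,4-dien-1-yl)methyl]-3-(2,2-dimethyl-3,5-dioxoheptanoyl)-5,7-dihydroxy-3,4-dihydro-2H-chromen-2-one (labile C3 epimers) | CCCC(=O)c1c(O)c(CC2=C(O)C(C)(C)C(O)=C(C(=O)CC)C2=O)c(O)c2CC(C(=O)C(C)(C)C(=O)CC(=O)CC)C(=O)Oc12 | intermediate
18 | 2,2'-[(5-butanoyl-2,4,6-trihydroxy-1,3-phenylene)bis(methylene)]bis(3,5-dihydroxy-4,4-dimethyl-6-propanoylcyclohexa-2,5-dien-1-one) | CCCC(=O)c1c(O)c(CC2=C(O)C(C)(C)C(O)=C(C(=O)CC)C2=O)c(O)c(CC2=C(O)C(C)(C)C(O)=C(C(=O)CC)C2=O)c1O | target

**Step count and risks**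

Total step count: 7.
Longest linear sequence: 5 steps (1 → 3 → 5 → 13 → 16 → 18; the branch 7 → 9 → 12 → 13 → 16 → 18 is equally long).

Steps most likely to fail:

Step 7. The base-mediated closure may be undermined by scrambling of the benzylic CH2 bridges (retro-Michael loss of a triketone unit from the liberated phenoxide), by retro-Claisen cleavage at the quaternary carbon, or by O-acylation that does not return to the C-acylation manifold. The fallback drops the base altogether and changes the mechanism to a thermal one. Setting out from 16, heating in dilute toluene at 110 °C should extrude the phenol from each β-keto aryl ester to give the α-oxoketene, 1-{3,5-bis[2-(2,2-dimethyl-3,5-dioxoheptanoyl)-3-oxoprop-2-en-1-yl]-2,4,6-trihydroxyphenyl}butan-1-one F1, which is not isolated. Each ketene should be captured at carbon by the neighbouring 1,3-diketone enol (C-acylation of 1,3-dicarbonyl compounds by acylketenes is known), while capture by the phenol or by the enol oxygen is reversible at this temperature. The sequence comes back to the route at 18.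

Step 6. Chemoselectivity may be lost under the one-pot hydrogenation: incomplete N–O cleavage next to over-reduction of the aryl ketone, or acylation of the freshly liberated enaminone by the aryl lactone before it is hydrolysed. The fallback separates the two reductions and replaces catalytic hydrogenation by two mechanistically different reagents. Setting out from 13, conjugate hydride transfer from Hantzsch ester (diethyl 2,6-dimethyl-1,4-dihydropyridine-3,5-dicarboxylate; silica gel, toluene, 60 °C) should reduce only the alkylidene β-keto lactones and give 14, now isolated. N–O cleavage with Mo(CO)6 in MeCN–H2O at 80 °C should then give 15, and 1 M HCl–THF should hydrolyse it. This passes only through compounds already in the list (F0) and comes back to the route at 16.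

Step 5. The second condensation may stall on the strongly hydrogen-bonded dialdehyde, or the aldehydes and the 3-acylcoumarin may be diverted into stable amine adducts. The fallback forms the aryl–CH2–C bonds at the CH2 oxidation level through ortho-quinone methides instead of aldehydes. Setting out from 1, Friedel–Crafts acylation with 4 (AlCl3, PhNO2) should give 1-(2,4,6-trihydroxyphenyl)butan-1-one F2. A twofold Mannich reaction (aqueous CH2O, Me2NH, EtOH, 0 → 25 °C) should give 1-{3,5-bis[(dimethylamino)methyl]-2,4,6-trihydroxyphenyl}butan-1-one F3. Heating F3 with 12 (2.2 equiv) in toluene at reflux should eliminate dimethylamine to the ortho-quinone methides, which add the β-keto ester at its active methylene; a final treatment with catalytic TsOH completes lactonisation, the hindered ketone disfavouring chromene formation. The sequence comes back to the route at 14, which is then carried through the conditions of step 6 (N–O hydrogenolysis and hydrolysis only).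

**Further compounds**

F1 | step 7 | 1-{3,5-bis[2-(2,2-dimethyl-3,5-dioxoheptanoyl)-3-oxoprop-2-en-1-yl]-2,4,6-trihydroxyphenyl}butan-1-one (bis-acylketene) | CCCC(=O)c1c(O)c(CC(=C=O)C(=O)C(C)(C)C(=O)CC(=O)CC)c(O)c(CC(=C=O)C(=O)C(C)(C)C(=O)CC(=O)CC)c1O
F0 | step 6 | none | none
F2 | step 5 | 1-(2,4,6-trihydroxyphenyl)butan-1-one | CCCC(=O)c1c(O)cc(O)cc1O
F3 | step 5 | 1-{3,5-bis[(dimethylamino)methyl]-2,4,6-trihydroxyphenyl}butan-1-one | CCCC(=O)c1c(O)c(CN(C)C)c(O)c(CN(C)C)c1O
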